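## The problem

The target 26 (C30H22O15) is a linear phlorotannin pentamer: five benzene rings A to E held together only by four diaryl ether oxygens, with eleven free phenolic hydroxyls and no carbon–carbon bond between rings. Every bridging oxygen sits on a ring carbon whose two neighbours are also oxygenated (ring B C1, ring C C1, ring D C1, ring E C1). At the B–C and D–E junctions the partner carbon (ring B C6, ring D C6) has a further ortho oxygen, so these two are tri-ortho-substituted diaryl ethers, the class that resists copper-mediated coupling most. All rings are electron-rich, so plain SNAr is excluded unless the electrophile borrows a removable acceptor. There is no stereocentre and no configurationally stable axis; the problem is one of regiochemistry, namely which oxygens become bridges and which stay free. The free polyphenol is air-sensitive in base and awkward to purify, so the hydroxyls must travel masked and be released last by a method that spares aryl–O–aryl bonds. Ring B invites ring synthesis: its C1 oxygen is para to the C4 oxygen and flanked by the C2 oxygen and the C6 aryloxy group, with hydrogens at C3 and C5. This is the 4-alkoxyphenol pattern that results when a 2-alkoxyvinyl(alkoxy)carbene chromium complex (C2, C3, C4), a terminal alkynyl ether (C5, C6) and one CO ligand (C1) are joined, and the hydroxyl so formed is the one that must later carry ring A.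

## Retrosynthesis

**26 to undecamethyl ether 25.** The eleven O–CH3 bonds are cut first. Methyl ethers are preferred to benzyl or silyl groups because every monomer is a catalogue compound in this form and because they add least bulk to junctions that are already crowded. They should also be inert to butyllithium at −78 °C, peracid, copper/phosphate at 100 °C and the chromium carbene. The price is one forcing step at the end: BBr3 must cleave eleven alkyl–oxygen bonds and none of the four aryl–oxygen–aryl bonds.

**25 to tetramer phenol 23 and 1-iodo-3,5-dimethoxybenzene 24.** The A–B ether is cut at ring A C1–O. The opposite polarity would need a leaving group on ring B C1 between two oxygen substituents. The chosen cut makes the electrophile an unhindered iodide and leaves the flanked oxygen as nucleophile, which copper/picolinic acid catalysis is built for. 23 is simpler by one ring and has a single free hydroxyl.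

**23 to alkynyl ether 21 and carbene complex 18 (key disconnection).** Three C–C bonds of ring B are cut (C4–C5, C6–C1, C1–C2), and C1 is traced back to a CO ligand of 18. The rival cut is the aryl C6–O bond: coupling of phenol 9 with a 2-bromobenzaldehyde, then Dakin oxidation. It is shorter on paper and is held in reserve. It would, however, ask the most valuable phenol of the route, flanked by two methoxy groups, to attack an ortho-substituted bromide, the least favourable copper coupling of the four junctions. The ring synthesis moves all bond formation away from the crowded oxygen: that oxygen is first attached to a two-carbon unit, and ring B then grows around it. The phenol that emerges is free exactly where ring A must go, so no protecting-group step separates the key step from the next coupling. The forward reaction must insert the alkyne with its aryloxy carbon distal to the carbene carbon, insert CO before cyclising, and release the arene from chromium under mild conditions.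

**18 to alkynylcarbene 16, then to (trimethylsilyl)acetylene 12 and Cr(CO)6 13.** The enol ether C3–O bond is cut (conjugate addition of methanol to an alkynylcarbene complex), then the carbene carbon–alkyne bond and the O–CH3 bond (Fischer carbene synthesis). Silicon protects the alkyne through acylchromate formation and methylation and is removed by the same methoxide that catalyses the addition. With both alkoxy groups methoxy, alkoxide exchange at the carbene carbon is degenerate.

**21 to dichlorovinyl ether 11, then to phenol 9 and trichloroethylene 10.** The O–C(sp) bond is cut. Addition of the phenoxide to dichloroacetylene, generated in the flask from 10, puts the two-carbon unit on the flanked oxygen without a metal catalyst. Butyllithium then converts 11 into the terminal alkyne. 11 is the storable form; 21 is made immediately before use.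

**9 to aldehyde 7, then to D–E phenol 5 and 4-bromo-2,6-dimethoxybenzaldehyde 6.** The ring C C4–O bond is cut with the flanked ring D oxygen as nucleophile; ring C C4 has two hydrogen neighbours. The formyl group of 6 serves as para acceptor for the coupling and as latent ring C C1 hydroxyl, revealed by Dakin oxidation, so no protecting group is needed.

**5 to aldehyde 3, then to 2,4,6-trimethoxyphenol 1 and 2-bromo-4,6-dimethoxybenzaldehyde 2.** The same logic applies at ring D C6–O. This is the one tri-ortho ether made by coupling. It is placed first, on two cheap monomers, where excess reagent and forcing conditions cost little, and the ortho formyl group assists the copper step.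

## Roads not taken

**Alternative 1:** Ring C as a doubly activated electrophile.
- **Cut:** both ether bonds of ring C (C1–O and C4–O).
- **Forward step:** the cationic complex A2, [CpRu(η6-2,5-dichloro-1,3-dimethoxybenzene)]PF6, would take the D–E phenoxide (phenol 5 of the present route) at C5, then the phenoxide of the A–B phenol A3 at C2. Photolysis in acetonitrile would release the undecamethyl ether A1, which is the same compound as 25.
- **Merits:** 2 + 1 + 2 convergence and a shorter longest linear sequence; SNAr on ruthenium-bound chloroarenes runs near room temperature and is established for diaryl ethers; the endgame is identical.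
- **Weak points:** the second displacement occurs at a carbon between two methoxy groups, with an ortho-substituted phenoxide, on a complex already deactivated by three donor oxygens. The order of the two displacements must be clean, ruthenium is stoichiometric, and A3 contains a flanked ether needing its own synthesis.
- **Comparison:** in convergence and step count this road is better. The chosen plan sets against it that the B–C junction, where the ruthenium route is most exposed, is not made by substitution at an aryl carbon at all.

**Alternative 2:** Ring E by polyketide-type Claisen cyclisation.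
- **Cut:** the ring E C1–C2 bond, and behind it the whole ring to an acyclic triketide.
- **Forward step:** Mg(OMe)2 would fold the 6-aryloxy-3,5-dioxohexanoate A5 so that the aryloxy-bearing C6 carbanion attacks the ester carbonyl. Enolisation would give pentamer A4, with ring E as free triol and rings A to D as methyl ethers.
- **Merits:** the D–E oxygen is introduced on a CH2 group by simple alkylation, so no tri-ortho coupling is needed; the ring closure is metal-free and biomimetic; ring E arrives unprotected.
- **Weak points:** C6 is the least acidic methylene (C2 and C4 lie between two carbonyls), so closure competes with O-acylation to a 4-hydroxy-2-pyrone, the usual fate of 3,5-dioxo esters. The step comes at the end of a long linear build-up of the A–B–C–D tetramer, which still contains the B–C junction. Eight methyl ethers must then be cleaved beside three free hydroxyls.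
- **Comparison:** cheap reagents and no transition metal in the ring-forming step are real advantages. The chosen plan answers with a closure in which each ring carbon has only one place to go, and it spends the ring construction on the harder B–C junction.

**Alternative 3:** Ring D by cyclobutenone ring expansion.
- **Cut:** the ring D C3–C4 bond.
- **Forward step:** heating cyclobutenone A7 would open the four-membered ring to a dienylketene. Six-electron closure and tautomerisation would give the D–E hydroquinone A6.
- **Merits:** this is the closest mechanistic relative of the chosen key step, needs no metal, and has firmer precedent for oxygen-substituted cases. The ring E oxygen is attached at the four-membered-ring stage by addition–elimination, and the regiochemistry follows from the cyclobutenone substitution.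
- **Weak points:** A6 has two free hydroxyls (C1 and C4) that must be told apart before ring C can be attached, and it oxidises readily to the quinone. The precursor takes several steps. The ring synthesis is spent on the first junction, leaving C–D and B–C to conventional coupling on larger fragments.
- **Comparison:** as a single reaction the ring expansion is better precedented than a carbene benzannulation with an alkynyl aryl ether, and this must be conceded. The chosen plan offsets it by delivering a monophenol that needs no differentiation, by placing the ring synthesis late on the trimer where coupling is weakest, and by keeping the coupling/Dakin cycle as fallback at that point.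

Key step: step 9

Assumption: 18 is drawn as the E isomer, but its alkene geometry is immaterial because C3 of the complex becomes an aromatic carbon; compounds 1, 2, 6, 10, 12, 13 and 24 are taken as catalogue chemicals.

## Route

Step 1
Reactants: 1 2,4,6-trimethoxyphenol; 2 2-bromo-4,6-dimethoxybenzaldehyde
Product: 3 2,4-dimethoxy-6-(2,4,6-trimethoxyphenoxy)benzaldehyde
Conditions: CuI (10 mol%), picolinic acid (20 mol%), K3PO4, DMSO, 90 °C, argon
Reagents that add atoms: none
Why: Ullmann-type copper-catalysed O-arylation with the ligand system established for 2,6-disubstituted phenols; the ortho formyl group activates the C–Br bond and is the latent ring D C1 hydroxyl. The aldehyde has no α-hydrogen and should tolerate the weak base.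

Step 2
Reactants: 3 2,4-dimethoxy-6-(2,4,6-trimethoxyphenoxy)benzaldehyde
Product: 5 2,4-dimethoxy-6-(2,4,6-trimethoxyphenoxy)phenol, via D-E aryl formate 4 (not isolated)
Conditions: mCPBA (1.1 equiv), CH2Cl2, 0 °C; aq. Na2S2O3 wash; then K2CO3 (cat.), MeOH, rt
Reagents that add atoms: mCPBA, OOC(=O)c1cccc(Cl)c1
Why: Dakin-type Baeyer–Villiger oxidation; in the Criegee adduct the electron-rich 2,4,6-trioxygenated aryl group migrates in preference to hydrogen, and methanolysis of formate 4 frees the ring D C1 hydroxyl. One equivalent of peracid at 0 °C should limit oxidation of the rings.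

Step 3
Reactants: 5 2,4-dimethoxy-6-(2,4,6-trimethoxyphenoxy)phenol; 6 4-bromo-2,6-dimethoxybenzaldehyde
Product: 7 4-[2,4-dimethoxy-6-(2,4,6-trimethoxyphenoxy)phenoxy]-2,6-dimethoxybenzaldehyde
Conditions: CuI (10 mol%), picolinic acid (20 mol%), K3PO4, DMSO, 90 °C, argon
Reagents that add atoms: none
Why: Ullmann-type O-arylation as in step 1; the flanked ring D phenoxide meets a para-formyl bromide with no ortho substituent, the favourable polarity for this junction.

Step 4
Reactants: 7 4-[2,4-dimethoxy-6-(2,4,6-trimethoxyphenoxy)phenoxy]-2,6-dimethoxybenzaldehyde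
Product: 9 4-[2,4-dimethoxy-6-(2,4,6-trimethoxyphenoxy)phenoxy]-2,6-dimethoxyphenol, via C-D-E aryl formate 8 (not isolated)
Conditions: mCPBA (1.1 equiv), CH2Cl2, 0 °C; aq. Na2S2O3 wash; then K2CO3 (cat.), MeOH, rt
Reagents that add atoms: mCPBA, OOC(=O)c1cccc(Cl)c1
Why: Dakin-type Baeyer–Villiger oxidation; the 4-aryloxy-2,6-dimethoxyphenyl group has the donor pattern of 2,4,6-trimethoxybenzaldehyde, for which aryl migration is the standard outcome. This reveals the ring C C1 hydroxyl.

Step 5
Reactants: 9 4-[2,4-dimethoxy-6-(2,4,6-trimethoxyphenoxy)phenoxy]-2,6-dimethoxyphenol; 10 trichloroethylene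
Product: 11 2-{[(E)-1,2-dichloroethenyl]oxy}-5-[2,4-dimethoxy-6-(2,4,6-trimethoxyphenoxy)phenoxy]-1,3-dimethoxybenzene
Conditions: K2CO3, DMF, 70 °C
Reagents that add atoms: none
Why: Base-mediated vinylation of a phenol with trichloroethylene: K2CO3 eliminates HCl to give dichloroacetylene in the flask, and anti addition of the phenoxide gives the (E)-1,2-dichlorovinyl ether. The small linear electrophile should be indifferent to the two ortho methoxy groups.

Step 6
Reactants: 12 (trimethylsilyl)acetylene; 13 chromium hexacarbonyl Cr(CO)6
Product: 16 pentacarbonyl[1-methoxy-3-(trimethylsilyl)prop-2-yn-1-ylidene]chromium, via lithium (trimethylsilyl)acetylide 14 (not isolated), via lithium acylchromate 15 (not isolated)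
Conditions: n-BuLi, THF, −78 °C; Cr(CO)6, −78 °C to 0 °C; MeOTf, −40 °C to 0 °C
Reagents that add atoms: methyl triflate, COS(=O)(=O)C(F)(F)F
Why: Fischer carbene synthesis: the acetylide adds to a CO ligand to give acylchromate 15, and O-methylation by the hard electrophile gives the alkynyl(methoxy)carbene complex of zerovalent chromium.

Step 7
Reactants: 16 pentacarbonyl[1-methoxy-3-(trimethylsilyl)prop-2-yn-1-ylidene]chromium
Product: 18 pentacarbonyl[(2E)-1,3-dimethoxyprop-2-en-1-ylidene]chromium, via ethynylcarbene complex 17 (not isolated)
Conditions: NaOMe (10 mol%), MeOH, THF, −78 °C to −20 °C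
Reagents that add atoms: methanol, CO
Why: Alkoxide-catalysed Michael addition of an alcohol to an alkynylcarbene complex; methoxide first removes silicon from the strongly acceptor-substituted alkyne and then adds to C3 of 17, while exchange at the carbene carbon is degenerate. The push-pull alkene can equilibrate, so the E isomer should prevail.

Step 8
Reactants: 11 2-{[(E)-1,2-dichloroethenyl]oxy}-5-[2,4-dimethoxy-6-(2,4,6-trimethoxyphenoxy)phenoxy]-1,3-dimethoxybenzene
Product: 21 2-(ethynyloxy)-5-[2,4-dimethoxy-6-(2,4,6-trimethoxyphenoxy)phenoxy]-1,3-dimethoxybenzene, via chloroethynyl ether 19 (not isolated), via lithium aryloxyacetylide 20 (not isolated)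
Conditions: n-BuLi (2.2 equiv), THF, −78 °C to −40 °C; then H2O, −78 °C to 0 °C; used at once
Reagents that add atoms: none
Why: Dichlorovinyl ether route to ynol ethers: butyllithium-induced dehydrochlorination gives 19, chlorine–lithium exchange gives 20, and protonation gives the terminal alkynyl ether. At −78 °C this should outrun ortho-lithiation of the methoxyarenes, and an aryl ynol ether has no β-hydrogen for retro-ene loss of ketene.

Step 9
Reactants: 21 2-(ethynyloxy)-5-[2,4-dimethoxy-6-(2,4,6-trimethoxyphenoxy)phenoxy]-1,3-dimethoxybenzene; 18 pentacarbonyl[(2E)-1,3-dimethoxyprop-2-en-1-ylidene]chromium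
Product: 23 2,4-dimethoxy-6-{4-[2,4-dimethoxy-6-(2,4,6-trimethoxyphenoxy)phenoxy]-2,6-dimethoxyphenoxy}phenol, via tricarbonylchromium arene complex 22 (not isolated)
Conditions: 18 (1.5 equiv), THF, 50 °C, argon, slow addition of 21; then air, Et2O, rt
Reagents that add atoms: none
Why: Dötz benzannulation, a formal [3+2+1] assembly of ring B. Thermal loss of one CO from 18 opens a site for alkyne 21, which inserts into the Cr=C bond with its unsubstituted carbon bonding to the carbene carbon (C4–C5), so that the aryloxy-bearing carbon becomes the new carbene centre. CO insertion there (C6–C1) gives an η4-dienylketene, and six-electron electrocyclisation onto the methoxy-bearing alkene terminus (C1–C2) closes the six-membered ring as a cyclohexadienone that tautomerises to the phenol, first held as the Cr(CO)3 complex 22 and released by air. The closest known reaction type is the benzannulation of alkenyl(alkoxy)carbene chromium complexes with terminal alkynes, where the substituted alkyne carbon ends next to the CO-derived carbon; 1-alkoxyalkynes have been used as partners only occasionally. No stereocentre is formed. The selectivity needed is the orientation of alkyne insertion: the contrast between hydrogen and the bulky aryloxy group, the nucleophilic character of the terminal carbon of an ynol ether, and oxygen stabilisation of the new carbene centre all direct the aryloxy carbon to C6. The carbene methoxy ends at C4, para to the new hydroxyl, and the vinyl methoxy at C2.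

Step 10
Reactants: 23 2,4-dimethoxy-6-{4-[2,4-dimethoxy-6-(2,4,6-trimethoxyphenoxy)phenoxy]-2,6-dimethoxyphenoxy}phenol; 24 1-iodo-3,5-dimethoxybenzene
Product: 25 2-(3,5-dimethoxyphenoxy)-1,5-dimethoxy-3-{4-[2,4-dimethoxy-6-(2,4,6-trimethoxyphenoxy)phenoxy]-2,6-dimethoxyphenoxy}benzene
Conditions: CuI (10 mol%), picolinic acid (20 mol%), K3PO4, DMSO, 100 °C, argon
Reagents that add atoms: none
Why: Ullmann-type O-arylation of a flanked phenoxide with an unhindered aryl iodide, the polarity for which this ligand system is suited. Exclusion of air protects the 4-methoxyphenol unit from oxidation.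

Step 11
Reactants: 25 2-(3,5-dimethoxyphenoxy)-1,5-dimethoxy-3-{4-[2,4-dimethoxy-6-(2,4,6-trimethoxyphenoxy)phenoxy]-2,6-dimethoxyphenoxy}benzene
Product: 26 CNP0018313.0 (the free undecahydroxy pentamer)
Conditions: BBr3 (excess), CH2Cl2, −78 °C to rt, argon; then H2O, 0 °C; reverse-phase purification under argon
Reagents that add atoms: none
Why: Lewis-acid cleavage of aryl methyl ethers: each methoxy oxygen binds boron and bromide attacks the methyl carbon (SN2), a path closed to aryl–O–aryl bonds. Hydrolysis of the aryl borates gives the polyphenol, which has no vicinal hydroxyl pair and should survive an acidic, oxygen-free work-up.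

## Compound list

1 | 2,4,6-trimethoxyphenol | COc1cc(OC)c(O)c(OC)c1 | starting material
2 | 2-bromo-4,6-dimethoxybenzaldehyde | O=Cc1c(Br)cc(OC)cc1OC | starting material
3 | 2,4-dimethoxy-6-(2,4,6-trimethoxyphenoxy)benzaldehyde | O=Cc1c(OC)cc(OC)cc1Oc1c(OC)cc(OC)cc1OC | intermediate
4 | 2,4-dimethoxy-6-(2,4,6-trimethoxyphenoxy)phenyl formate | O=COc1c(OC)cc(OC)cc1Oc1c(OC)cc(OC)cc1OC | intermediate (not isolated)
5 | 2,4-dimethoxy-6-(2,4,6-trimethoxyphenoxy)phenol (D-E phenol) | Oc1c(OC)cc(OC)cc1Oc1c(OC)cc(OC)cc1OC | intermediate
6 | 4-bromo-2,6-dimethoxybenzaldehyde | O=Cc1c(OC)cc(Br)cc1OC | starting material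
7 | 4-[2,4-dimethoxy-6-(2,4,6-trimethoxyphenoxy)phenoxy]-2,6-dimethoxybenzaldehyde | O=Cc1c(OC)cc(Oc2c(OC)cc(OC)cc2Oc2c(OC)cc(OC)cc2OC)cc1OC | intermediate
8 | 4-[2,4-dimethoxy-6-(2,4,6-trimethoxyphenoxy)phenoxy]-2,6-dimethoxyphenyl formate | O=COc1c(OC)cc(Oc2c(OC)cc(OC)cc2Oc2c(OC)cc(OC)cc2OC)cc1OC | intermediate (not isolated)
9 | 4-[2,4-dimethoxy-6-(2,4,6-trimethoxyphenoxy)phenoxy]-2,6-dimethoxyphenol (C-D-E phenol) | Oc1c(OC)cc(Oc2c(OC)cc(OC)cc2Oc2c(OC)cc(OC)cc2OC)cc1OC | intermediate
10 | trichloroethylene | ClC=C(Cl)Cl | starting material
11 | 2-{[(E)-1,2-dichloroethenyl]oxy}-5-[2,4-dimethoxy-6-(2,4,6-trimethoxyphenoxy)phenoxy]-1,3-dimethoxybenzene | Cl/C=C(/Cl)Oc1c(OC)cc(Oc2c(OC)cc(OC)cc2Oc2c(OC)cc(OC)cc2OC)cc1OC | intermediate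
12 | (trimethylsilyl)acetylene | C#C[Si](C)(C)C | starting material
13 | chromium hexacarbonyl Cr(CO)6 | [C-]#[O+].[C-]#[O+].[C-]#[O+].[C-]#[O+].[C-]#[O+].[C-]#[O+].[Cr] | starting material
14 | lithium (trimethylsilyl)acetylide | [Li]C#C[Si](C)(C)C | intermediate (not isolated)
15 | lithium pentacarbonyl[1-oxido-3-(trimethylsilyl)prop-2-yn-1-ylidene]chromate | C[Si](C)(C)C#CC([O-])=[Cr].[Li+].[C-]#[O+].[C-]#[O+].[C-]#[O+].[C-]#[O+].[C-]#[O+] | intermediate (not isolated)
16 | pentacarbonyl[1-methoxy-3-(trimethylsilyl)prop-2-yn-1-ylidene]chromium | COC(C#C[Si](C)(C)C)=[Cr].[C-]#[O+].[C-]#[O+].[C-]#[O+].[C-]#[O+].[C-]#[O+] | intermediate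
17 | pentacarbonyl(1-methoxyprop-2-yn-1-ylidene)chromium | COC(C#C)=[Cr].[C-]#[O+].[C-]#[O+].[C-]#[O+].[C-]#[O+].[C-]#[O+] | intermediate (not isolated)
18 | pentacarbonyl[(2E)-1,3-dimethoxyprop-2-en-1-ylidene]chromium | CO/C=C/C(OC)=[Cr].[C-]#[O+].[C-]#[O+].[C-]#[O+].[C-]#[O+].[C-]#[O+] | intermediate
19 | 2-[(chloroethynyl)oxy]-5-[2,4-dimethoxy-6-(2,4,6-trimethoxyphenoxy)phenoxy]-1,3-dimethoxybenzene | ClC#COc1c(OC)cc(Oc2c(OC)cc(OC)cc2Oc2c(OC)cc(OC)cc2OC)cc1OC | intermediate (not isolated)
20 | lithium 2-{4-[2,4-dimethoxy-6-(2,4,6-trimethoxyphenoxy)phenoxy]-2,6-dimethoxyphenoxy}ethynide | [Li]C#COc1c(OC)cc(Oc2c(OC)cc(OC)cc2Oc2c(OC)cc(OC)cc2OC)cc1OC | intermediate (not isolated)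
21 | 2-(ethynyloxy)-5-[2,4-dimethoxy-6-(2,4,6-trimethoxyphenoxy)phenoxy]-1,3-dimethoxybenzene | C#COc1c(OC)cc(Oc2c(OC)cc(OC)cc2Oc2c(OC)cc(OC)cc2OC)cc1OC | intermediate
22 | tricarbonyl(η6-arene)chromium complex of phenol 23 | COc1cc(OC)c(O)c(Oc2c(OC)cc(Oc3c(OC)cc(OC)cc3Oc3c(OC)cc(OC)cc3OC)cc2OC)c1.[Cr].[C-]#[O+].[C-]#[O+].[C-]#[O+] | intermediate (not isolated)
23 | 2,4-dimethoxy-6-{4-[2,4-dimethoxy-6-(2,4,6-trimethoxyphenoxy)phenoxy]-2,6-dimethoxyphenoxy}phenol (B-C-D-E phenol) | COc1cc(OC)c(O)c(Oc2c(OC)cc(Oc3c(OC)cc(OC)cc3Oc3c(OC)cc(OC)cc3OC)cc2OC)c1 | intermediate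
24 | 1-iodo-3,5-dimethoxybenzene | COc1cc(I)cc(OC)c1 | starting material
25 | 2-(3,5-dimethoxyphenoxy)-1,5-dimethoxy-3-{4-[2,4-dimethoxy-6-(2,4,6-trimethoxyphenoxy)phenoxy]-2,6-dimethoxyphenoxy}benzene (undecamethyl ether) | COc1cc(OC)cc(Oc2c(OC)cc(OC)cc2Oc2c(OC)cc(Oc3c(OC)cc(OC)cc3Oc3c(OC)cc(OC)cc3OC)cc2OC)c1 | intermediate
26 | CNP0018313.0 | Oc1cc(O)cc(Oc2c(O)cc(O)cc2Oc2c(O)cc(Oc3c(O)cc(O)cc3Oc3c(O)cc(O)cc3O)cc2O)c1 | target

## Step count and risks

Total step count: 11. Longest linear sequence: 9 steps (steps 1, 2, 3, 4, 5, 8, 9, 10, 11, from 1). Steps 6 and 7 form the side branch to complex 18.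

**Step 9 (key step).**
- **Risk:** the aryloxy-stabilised vinylcarbene formed after alkyne insertion may be slow to take up CO. It could then cyclise without CO to a five-membered ring or insert a second alkyne. The terminal ynol ether may oligomerise at 50 °C before it is consumed. The push-pull complex 18 may lose its first CO sluggishly.
- **Fallback:** this sets out from phenol 9 and bromoaldehyde 2. Copper-catalysed coupling under the conditions of step 1 would give the tetramer aldehyde F1. Dakin oxidation as in step 2, through the tetramer aryl formate F2, returns to the route at 23.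

**Step 8.**
- **Risk:** the terminal aryloxyalkyne may oligomerise or hydrate during concentration and chromatography. Ortho-lithiation of the methoxyarene rings may compete if the temperature rises.
- **Fallback:** this sets out from 11. The acetylide 20 is trapped with chlorotrimethylsilane to give the trimethylsilyl ynol ether F3, which can be purified and stored. Desilylation (K2CO3, MeOH, 0 °C) just before the benzannulation returns to the route at 21, used in solution.

**Step 7.**
- **Risk:** the unhindered ethynylcarbene 17 may polymerise or suffer attack at the carbene carbon faster than conjugate addition. Desilylation may be incomplete, leaving a 3-silyl adduct.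
- **Fallback:** this sets out from 13 and avoids the alkyne. Reduction of Cr(CO)6 with potassium graphite C8K gives dipotassium pentacarbonylchromate F4. This is acylated with (E)-3-methoxyacryloyl chloride F5, made from (E)-3-methoxyacrylic acid and oxalyl chloride, to give the potassium acylchromate F6. O-Methylation with MeOTf returns to the route at 18 with the E geometry fixed by the acid chloride.

**Step 10.**
- **Risk:** C–O bond formation may be slow because the flanked phenoxide and its neighbouring oxygens chelate copper, and the electron-rich phenoxide may degrade oxidatively at 100 °C.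
- **Fallback:** this sets out from iodide 24. Oxidation with mCPBA and TsOH in the presence of 1,3,5-trimethoxybenzene gives (3,5-dimethoxyphenyl)(2,4,6-trimethoxyphenyl)iodonium tosylate F7. Metal-free arylation of the potassium salt of 23 (t-BuOK, THF, rt) transfers the 3,5-dimethoxyphenyl group and returns to the route at 25.

**Step 11.**
- **Risk:** cleavage of the eleven ethers may be incomplete, giving partial methyl ethers that cannot be separated as free phenols, and material may be lost to oxidation during isolation.
- **Fallback:** this sets out from 25. The crude BBr3 product is peracetylated (Ac2O, pyridine) to the undecaacetate F8, which is purified on silica; incompletely demethylated acetates are separated and resubmitted. Deacetylation (NaOMe cat., MeOH, argon, then acidic resin) returns to the route at 26.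

## Further compounds

F1 | step 9 | 2-{4-[2,4-dimethoxy-6-(2,4,6-trimethoxyphenoxy)phenoxy]-2,6-dimethoxyphenoxy}-4,6-dimethoxybenzaldehyde (tetramer aldehyde) | O=Cc1c(OC)cc(OC)cc1Oc1c(OC)cc(Oc2c(OC)cc(OC)cc2Oc2c(OC)cc(OC)cc2OC)cc1OC
F2 | step 9 | 2-{4-[2,4-dimethoxy-6-(2,4,6-trimethoxyphenoxy)phenoxy]-2,6-dimethoxyphenoxy}-4,6-dimethoxyphenyl formate (tetramer aryl formate) | O=COc1c(OC)cc(OC)cc1Oc1c(OC)cc(Oc2c(OC)cc(OC)cc2Oc2c(OC)cc(OC)cc2OC)cc1OC
F3 | step 8 | trimethylsilyl ynol ether of 21, (2-{4-[2,4-dimethoxy-6-(2,4,6-trimethoxyphenoxy)phenoxy]-2,6-dimethoxyphenoxy}ethynyl)trimethylsilane | C[Si](C)(C)C#COc1c(OC)cc(Oc2c(OC)cc(OC)cc2Oc2c(OC)cc(OC)cc2OC)cc1OC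
F4 | step 7 | dipotassium pentacarbonylchromate K2Cr(CO)5 | [K+].[K+].[Cr-2].[C-]#[O+].[C-]#[O+].[C-]#[O+].[C-]#[O+].[C-]#[O+]
F5 | step 7 | (E)-3-methoxyacryloyl chloride | CO/C=C/C(Cl)=O
F6 | step 7 | potassium pentacarbonyl[(2E)-3-methoxy-1-oxidoprop-2-en-1-ylidene]chromate | CO/C=C/C([O-])=[Cr].[K+].[C-]#[O+].[C-]#[O+].[C-]#[O+].[C-]#[O+].[C-]#[O+]
F7 | step 10 | (3,5-dimethoxyphenyl)(2,4,6-trimethoxyphenyl)iodonium tosylate | COc1cc(OC)cc([I+]c2c(OC)cc(OC)cc2OC)c1.Cc1ccc(S(=O)(=O)[O-])cc1
F8 | step 11 | undecaacetate of 26 | CC(=O)Oc1cc(OC(C)=O)cc(Oc2c(OC(C)=O)cc(OC(C)=O)cc2Oc2c(OC(C)=O)cc(Oc3c(OC(C)=O)cc(OC(C)=O)cc3Oc3c(OC(C)=O)cc(OC(C)=O)cc3OC(C)=O)cc2OC(C)=O)c1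
A1 | alternative 1 | pentamer undecamethyl ether (identical with 25) | COc1cc(OC)cc(Oc2c(OC)cc(OC)cc2Oc2c(OC)cc(Oc3c(OC)cc(OC)cc3Oc3c(OC)cc(OC)cc3OC)cc2OC)c1
A2 | alternative 1 | (η5-cyclopentadienyl)(η6-2,5-dichloro-1,3-dimethoxybenzene)ruthenium hexafluorophosphate | COc1cc(Cl)cc(OC)c1Cl.[Ru+2].c1cc[cH-]c1.F[P-](F)(F)(F)(F)F
A3 | alternative 1 | 2-(3,5-dimethoxyphenoxy)-3,5-dimethoxyphenol (A-B phenol) | COc1cc(OC)cc(Oc2c(O)cc(OC)cc2OC)c1
A4 | alternative 2 | pentamer with ring E as free 2,4,6-triol and rings A to D as methyl ethers (octamethyl ether of 26) | Oc1cc(O)c(Oc2cc(OC)cc(OC)c2Oc2cc(OC)c(Oc3cc(OC)cc(OC)c3Oc3cc(OC)cc(OC)c3)c(OC)c2)c(O)c1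
A5 | alternative 2 | methyl 3,5-dioxo-6-(aryloxy)hexanoate, aryl being the permethylated A-B-C-D tetramer bound through ring D C6 | COC(=O)CC(=O)CC(=O)COc1cc(OC)cc(OC)c1Oc1cc(OC)c(Oc2cc(OC)cc(OC)c2Oc2cc(OC)cc(OC)c2)c(OC)c1
A6 | alternative 3 | 2-methoxy-6-(2,4,6-trimethoxyphenoxy)benzene-1,4-diol (D-E hydroquinone) | COc1cc(O)cc(Oc2c(OC)cc(OC)cc2OC)c1O
A7 | alternative 3 | 4-hydroxy-4-(1-methoxyethenyl)-3-(2,4,6-trimethoxyphenoxy)cyclobut-2-en-1-one (racemic) | COC(=C)C1(O)C(Oc2c(OC)cc(OC)cc2OC)=CC1=O
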